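Numbering used throughout (rearranged-drimane convention): ring A = C1–C5 and C10, ring B = C5–C10, C11 = the methylene between C8 and the five-membered ring C. β is the face of the C5 methyl, α the opposite face.

## Structural features

Dysidenone B joins a trans-fused Δ3-octalin (ring A with the C3=C4 alkene and a C4 methyl, ring B saturated) through the C11 methylene at C8 to a cyclopentenone (ring C). Ring C carries a tertiary alcohol and a methyl ester on one carbon, a methoxy enol ether and a ketone. Ring B holds four contiguous stereocentres: quaternary C5 (methyl), C10 (H), C9 (H and methyl) and quaternary C8 (methyl and C11). The C5 methyl, the C9 methyl and C11 are β, while H10, H9 and the C8 methyl are α, so the C5 and C9 methyls are 1,3-diaxial and C9 has the less stable configuration. Ring C adds two adjacent stereocentres (the carbinol carbon and the CH bearing C11) that have no close contact with the decalin stereocentres. Fragile points are the ring-C CH (α to a vinylogous ester carbonyl, epimerised by base), the tertiary α-hydroxy ester (retro-aldol type cleavage) and the C3=C4 alkene beside quaternary C5 (cationic 1,2-shifts in acid). The real difficulty is the C8–C9–C10–C5 array, a quaternary carbon next to an axial secondary methyl next to a ring-fusion hydrogen, in a purely hydrocarbon environment. The key step uses the position of C8 between C7 and C9 in ring B: ring B can be grown from a cyclopentanone (C5, C6, C7, C9, C10) by inserting C8 with its methyl and an ester (the future C11), leaving a C9 ketone for the C9 methyl.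

## Logic of the disconnections

24 ⇒ 23. The ring-C bond between the carbinol carbon and the CH carbon is cut and the ester carbon is put back into the ring (formal loss of methanol), which restores a six-membered 2-hydroxy-1,4-quinone. The reason is that ring C has exactly the oxidation level of 23 plus methanol, so a benzilic ester shift connects them without redox steps. The gain is that both ring-C stereocentres and the labile hydroxy ester vanish into a flat ring. The demand is that methoxide attacks the carbonyl carbon that carries the hydroxyl of 23; the shift gets no stereochemical help from the decalin, so 24 must be separated from its ring-C diastereomers.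

23 ⇒ 22 ⇒ 21. Two C–O changes are undone: the hydroxyl of 23 returns to the methyl ether of 22, and the two quinone carbonyls return to the methoxy groups of 21. The reason is that the arene is inert to everything needed for C11. The gain is a robust, symmetric aryl unit. The demand is an oxidation that spares the C3=C4 alkene and a hydrolysis that removes only the methoxy group next to the alkyl chain.

21 ⇒ 20 ⇒ 16 + 18 (from 17). The C11–aryl bond is cut. C11 is neopentyl, so substitution at C11 is not an option; the bond is made by carbonyl addition and the extra oxygen is removed afterwards. The gain is a split into a decalin and a commercial arene. The demand is addition of a di-ortho-substituted aryllithium to a hindered aldehyde, and a deoxygenation that avoids a C11 cation (1,2-shifts, attack by the alkene).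

16 ⇒ 15 ⇒ 14. Only the oxidation level of C11 changes, so the aldehyde carbon is traced back to the ester carbon that the key step brings in. No skeletal bond is cut. The demand is reduction and reoxidation at a neopentyl position without touching the alkene.

14 ⇒ 13 ⇒ 12. The C9–CH3 bond is cut by way of C9=CH2 back to the C9 carbonyl. The reason is that the key step leaves a ketone at C9. The gain is removal of the axial methyl stereocentre. The demand is olefination of a ketone flanked by a quaternary and a tertiary carbon without epimerising C10, then hydrogen delivery to the α-face only, faster than to C3=C4.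

12 ⇒ 11. Only the C10–H configuration changes. The reason is that the precursor of the key step is stable only with a cis ring fusion. The demand is an equilibration that ends on the trans side.

11 ⇒ 8 + 10. The C8–C9 and C7–C8 bonds are cut and C7–C9 is restored, which contracts ring B to the cyclopentanone and removes C8 with its methyl and ester. The gain is the largest of the route: the congested quaternary C8 leaves together with two carbons, and what remains is a simple bicyclic ketone. The demand is migration of C7 (not C10) and reagent-controlled delivery of the ester to the β-face of C8.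

8 ⇒ 7. The C3=C4 double bond is cut (metathesis in the forward sense). The gain is that ring A opens to a monocyclic ketone with two alkenyl arms. The demand is closure onto a 1,1-disubstituted alkene next to a quaternary carbon.

7 ⇒ 6 (from 4) + 5. The C1–C10 bond is cut. The reason is that C10 is the α-carbon of the ketone. The demand is an enolate of defined regiochemistry on the more hindered side, which is why 4 is isolated.

4 ⇒ 1 + 2. The C4–C5 bond is cut. The gain is that the only stereocentre carried into the key step, quaternary C5, comes from a commercial enone by catalytic conjugate addition. The demand is high enantioselectivity on a five-membered enone.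

10 ⇒ 9. The C=N2 unit is traced back to a C–acetyl bond; deacylative diazo transfer gives the α-alkyl diazo ester that direct diazo transfer to a simple ester cannot give.

## Other disconnections considered

Alternative 1: The cut runs through C9–C10 and C4–C5 and opens both rings to the acyclic enyne A1, a malonate carrying an ethynyl group (C9) and an E-trisubstituted alkene (C5=C10) that ends in a silyl enol ether (C3–C4). In the forward step a cationic monovalent gold complex of an axially chiral bisphosphine, (DTBM-MeO-BIPHEP)(AuCl)2 (whichever enantiomer leads to A2) activated with AgSbF6, binds the alkyne. C10 attacks C9 in a 6-exo-dig closure of ring B, C4 of the enol ether traps the C5 cation and closes ring A, and protodeauration should leave the trans-decalin A2 with a C9 methylene, a C3 ketone and a C8 diester.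
- In its favour: both rings, C5 and C10 are set at once, the trans fusion follows from anti addition across the E-alkene, and the C9 methylene arrives without olefination of a hindered ketone.
- Against it: C8 is not a stereocentre in A2. Its two diastereotopic esters must be told apart, one taken down to CH3 and the other to the C11 aldehyde, with no reliable handle. The C3 ketone must then become the C3=C4 alkene regioselectively. A1 needs an alkynylated malonate, an E-alkene and a regiodefined enol ether, and an enol ether as terminating nucleophile is less well supported in such gold cyclisations than arenes or phenols.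
- Comparison: on ring fusion and on the C9 methylene this plan is better than the chosen one, which needs a C10 equilibration and a difficult methylenation. On C8 it is worse, because the chosen key step delivers C8 as a defined stereocentre. The hydrogenation problem at C9 is the same in both, and both rely on a chiral catalyst for absolute configuration. In step count it would be longer (ester differentiation and ketone-to-alkene conversion after A2).

Alternative 2: In the retrosynthetic sense C8–C11, C9–CH3 and C5–CH3 are cut and C9–C11, C10–CH3 and C4–CH3 restored, which leads to the 11-aryl drim-7-ene A3. In the forward step BF3·OEt2 protonates C7=C8, and the C8 cation should trigger successive 1,2-shifts of C11, the C10 methyl, H5 and a C4 methyl, ending with loss of H3 to give A4, which is identical in structure with 21.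
- In its favour: A3 belongs to the configurational series of the natural drimanes and should be short to make from that chiral pool. One operation would create C8, C9 and C10, including the axial C9 methyl and the trans fusion, and the deoxygenated aryl unit is already in place.
- Against it: the C8 cation has competing exits. The axial H9 is better aligned for migration than the equatorial benzylic C11 and would lead to the isomeric skeleton with quaternary C9. Proton loss at each stage and capture of cations by the electron-rich arene are further exits. The outcome depends on small differences in cation energies, and skeletal isomers of this kind are hard to separate.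
- Comparison: in step economy and in the C9/C10 problem this plan is clearly better than the chosen one. In mechanistic control it is worse: the chosen plan makes each bond in a discrete step with a defined migrating group. Both converge on the same arene and share the same endgame.

Alternative 3: The cut runs through C4–C5 and C1–C10 and removes ring A. In the forward step a chiral oxazaborolidinium triflimide activates the enone A6, and a [4+2] addition of the diene A5 (its silyloxy-bearing terminus bonding to the β-carbon C5) should give the cis-fused decalin-9-one A7 with a C2=C3 silyl enol ether.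
- In its favour: it is very convergent, quaternary C5 and ring A arise in one catalyst-controlled step from two simple partners, and ring B is six-membered from the start.
- Against it: β,β-disubstituted enones are poor dienophiles, and under a strong Lewis acid the silyloxydiene can divert to stepwise Michael addition or desilylation. After A7, C8 still needs two C–C bonds with substrate-controlled stereochemistry. The C3 oxygen must be removed with the alkene placed at C3=C4 (the enol ether has it at C2=C3) in the presence of the C9 ketone.
- Comparison: catalyst control of C5 is equal in both plans, and ring-B size without ring expansion is a point for A7. On C8 the chosen key step is better, since it installs the quaternary carbon complete. The C10 and C9 tasks are the same. In step count this plan would be comparable before the key step and longer after it.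

Key step: step 5

Assumption: for the chiral NHC ligand of step 1 and the N,N′-dioxide of step 5 the antipode that delivers the required configuration is used; both ligand families derive from amino alcohols or amino acids available in either enantiomeric form.
Assumption: the decalin does not control the two ring-C stereocentres in step 15; 24 is taken as one separable diastereomer of that step.
Remark: C5 is S throughout, the ring fusion of 8 and 11 is cis, and the ester of 11 lies on the face of the C5 methyl, as 24 requires.

## Steps

Step 1
Reactants: 1 3-methylcyclopent-2-en-1-one; 2 prop-1-en-2-ylmagnesium bromide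
Product: 4 trimethyl{[(3S)-3-methyl-3-(prop-1-en-2-yl)cyclopent-1-en-1-yl]oxy}silane, via bromomagnesium enolate 3 (not isolated)
Conditions: Cu(OTf)2 (3 mol %), chiral hydroxyalkyl imidazolinium salt (NHC precursor, 4 mol %), Et2O, 0 °C; then TMSCl, Et3N, DMPU, 0 °C → rt
Reagents that add atoms: chlorotrimethylsilane, C[Si](C)(C)Cl
Why: Copper-catalysed asymmetric conjugate addition of the alkenyl Grignard reagent forms C4–C5 and sets quaternary C5 (S) under control of the catalyst formed from Cu(OTf)2 and the chiral NHC ligand. O-Silylation of the magnesium enolate fixes the C9=C10 enolate regiochemistry, which deprotonation of the ketone could not give.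

Step 2
Reactants: 4 trimethyl{[(3S)-3-methyl-3-(prop-1-en-2-yl)cyclopent-1-en-1-yl]oxy}silane; 5 4-iodobut-1-ene
Product: 7 (3S)-2-(but-3-en-1-yl)-3-methyl-3-(prop-1-en-2-yl)cyclopentan-1-one (mixture of C2 epimers), via lithium enolate 6 (not isolated)
Conditions: MeLi, THF, 0 °C; then 5, DMPU, −78 → 0 °C
Reagents that add atoms: none
Why: MeLi cleaves the O–Si bond to the regiodefined lithium enolate, which is C-alkylated by the primary iodide (enolate alkylation, C1–C10). The configuration at C10 is immaterial here because it is equilibrated after ring closure.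

Step 3
Reactants: 7 (3S)-2-(but-3-en-1-yl)-3-methyl-3-(prop-1-en-2-yl)cyclopentan-1-one
Product: 8 (3aS,7aS)-3a,4-dimethyl-2,3,3a,6,7,7a-hexahydro-1H-inden-1-one
Conditions: second-generation Grubbs catalyst (H2IMes)(PCy3)Cl2Ru=CHPh (5 mol %), CH2Cl2, 40 °C; then DBU, rt
Reagents that add atoms: none
Why: Ring-closing metathesis between the monosubstituted and the 1,1-disubstituted alkene closes ring A as a trisubstituted cyclohexene with loss of ethene. DBU then equilibrates C10 to the cis fusion, the more stable arrangement for a hydrindan-1-one with an angular methyl at the other fusion carbon.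

Step 4
Reactants: 9 methyl 2-methyl-3-oxobutanoate
Product: 10 methyl 2-diazopropanoate
Conditions: 4-acetamidobenzenesulfonyl azide, DBU, MeCN, 0 °C → rt
Reagents that add atoms: 4-acetamidobenzenesulfonyl azide, CC(=O)Nc1ccc(cc1)S(=O)(=O)N=[N+]=[N-]
Why: Deacylative diazo transfer (Regitz type): the enolate of 9 adds to the sulfonyl azide and the adduct fragments with transfer of the acetyl group to the sulfonamide nitrogen. The volatile diazo ester is kept and used as a solution and is not concentrated to dryness.

Step 5
Reactants: 8 (3aS,7aS)-3a,4-dimethyl-2,3,3a,6,7,7a-hexahydro-1H-inden-1-one; 10 methyl 2-diazopropanoate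
Product: 11 methyl (2S,4aS,8aS)-2,4a,5-trimethyl-1-oxo-1,2,3,4,4a,7,8,8a-octahydronaphthalene-2-carboxylate
Conditions: Sc(OTf)3 (10 mol %), chiral N,N′-dioxide ligand of the pipecolic acid 2,6-diisopropylanilide type (propane-1,3-diyl bridge, enantiomer as required; 11 mol %), 10 (1.5 equiv, slow addition), CH2Cl2, 0 → 30 °C
Reagents that add atoms: none
Why: The complex formed from Sc(OTf)3 and the N,N′-dioxide binds the C9 carbonyl of 8, the diazo carbon of 10 adds to C9 from the convex face of the cis-hydrindanone to give a diazonium alkoxide, and the ring bond C9–C7 antiperiplanar to the leaving N2 shifts to the diazo carbon with loss of dinitrogen; the closest known reaction type is the Lewis-acid-catalysed enantioselective homologation of ketones with α-alkyl-α-diazo esters to α-quaternary β-keto esters (Tiffeneau–Demjanov type). No ring is closed by a cyclisation: ring B is enlarged from five to six members by this 1,2-shift, which forms C8–C9 and C7–C8 while the C9 carbonyl is regenerated. The one new stereocentre, C8, is fixed in the addition step, where the chiral ligand sphere around trivalent scandium selects the face of the diazo carbon, and the migration is then stereospecific; the ligand antipode is chosen so that the ester ends on the face of the C5 methyl, because the inherent bias of the substrate is expected to be small. The step needs migration of C7 and not of C10: the diazo ester approaches away from the substituted C10, which places the less substituted C7 antiperiplanar to N2, the usual preference of this reaction. Homologation should stop after one insertion because the ketone of 11, flanked by a quaternary and a tertiary carbon, is far more hindered than that of 8. C5 is untouched, and C10, though α to the activated ketone, is adjusted in step 6 in any case.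

Step 6
Reactants: 11 methyl (2S,4aS,8aS)-2,4a,5-trimethyl-1-oxo-1,2,3,4,4a,7,8,8a-octahydronaphthalene-2-carboxylate
Product: 12 methyl (2S,4aS,8aR)-2,4a,5-trimethyl-1-oxo-1,2,3,4,4a,7,8,8a-octahydronaphthalene-2-carboxylate
Conditions: MgBr2·OEt2, i-Pr2NEt, CH2Cl2, rt
Reagents that add atoms: none
Why: Epimerisation α to the ketone by soft enolisation; C10–H is the only enolisable hydrogen and the mild amine base avoids retro-Claisen opening of the non-enolisable β-keto ester. Equilibration runs through the magnesium chelate, which needs the ester near the C9=O plane (equatorial); only the trans-fused chair allows this without a syn-diaxial contact between C1 and the C8 methyl, and axial protonation of the enolate on the α-face leads to the same trans isomer.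

Step 7
Reactants: 12 methyl (2S,4aS,8aR)-2,4a,5-trimethyl-1-oxo-1,2,3,4,4a,7,8,8a-octahydronaphthalene-2-carboxylate
Product: 13 methyl (2S,4aS,8aS)-2,4a,5-trimethyl-1-methylidene-1,2,3,4,4a,7,8,8a-octahydronaphthalene-2-carboxylate
Conditions: Zn, CH2Br2, TiCl4, THF/CH2Cl2, 0 °C → rt
Reagents that add atoms: dibromomethane, BrCBr
Why: Takai–Lombardo methylenation: the small, oxophilic and non-basic methylene reagent made from Zn, CH2Br2 and TiCl4 olefinates hindered, epimerisable ketones and leaves esters untouched. C10 therefore keeps the configuration set in step 6, which a basic Wittig reagent would put at risk.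

Step 8
Reactants: 13 methyl (2S,4aS,8aS)-2,4a,5-trimethyl-1-methylidene-1,2,3,4,4a,7,8,8a-octahydronaphthalene-2-carboxylate
Product: 14 methyl (1R,2S,4aS,8aS)-1,2,4a,5-tetramethyl-1,2,3,4,4a,7,8,8a-octahydronaphthalene-2-carboxylate
Conditions: H2 (1 atm), PtO2, EtOAc, rt, stopped after one equivalent
Reagents that add atoms: none
Why: Heterogeneous syn hydrogenation of the 1,1-disubstituted exocyclic alkene, which should react faster than the trisubstituted C3=C4 alkene beside quaternary C5. The β-face of C9 lies under the syn-axial C5 methyl and beside the equatorial ester, so hydrogen should add from the α-face and place the new C9 methyl β (axial), as in 24.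

Step 9
Reactants: 14 methyl (1R,2S,4aS,8aS)-1,2,4a,5-tetramethyl-1,2,3,4,4a,7,8,8a-octahydronaphthalene-2-carboxylate
Product: 15 [(1R,2S,4aS,8aS)-1,2,4a,5-tetramethyl-1,2,3,4,4a,7,8,8a-octahydronaphthalen-2-yl]methanol
Conditions: LiAlH4, THF, 0 °C → reflux
Reagents that add atoms: none
Why: Hydride reduction of the hindered neopentyl ester to the primary alcohol. No stereocentre and no alkene is affected.

Step 10
Reactants: 15 [(1R,2S,4aS,8aS)-1,2,4a,5-tetramethyl-1,2,3,4,4a,7,8,8a-octahydronaphthalen-2-yl]methanol
Product: 16 (1R,2S,4aS,8aS)-1,2,4a,5-tetramethyl-1,2,3,4,4a,7,8,8a-octahydronaphthalene-2-carbaldehyde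
Conditions: Dess–Martin periodinane, CH2Cl2, rt
Reagents that add atoms: none
Why: Dess–Martin oxidation of a primary alcohol to the aldehyde. The aldehyde has no α-hydrogen, so it can neither epimerise nor enolise.

Step 11
Reactants: 16 (1R,2S,4aS,8aS)-1,2,4a,5-tetramethyl-1,2,3,4,4a,7,8,8a-octahydronaphthalene-2-carbaldehyde; 17 1,2,4,5-tetramethoxybenzene
Product: 20 O-{(2,3,5,6-tetramethoxyphenyl)[(1R,2S,4aS,8aS)-1,2,4a,5-tetramethyl-1,2,3,4,4a,7,8,8a-octahydronaphthalen-2-yl]methyl} S-methyl carbonodithioate (both C11 epimers), via aryllithium 18 (not isolated), via lithium alkoxide 19 (not isolated)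
Conditions: 17, n-BuLi, TMEDA, THF, 0 °C; then 16, −78 → 0 °C; then CS2; then MeI, rt
Reagents that add atoms: carbon disulfide, S=C=S; iodomethane, CI
Why: Directed ortho-lithiation of 17 between two methoxy groups gives 18, which adds to the non-enolisable aldehyde and forms the C11–aryl bond. The alkoxide is converted in the same flask to the S-methyl xanthate; the carbinol configuration does not matter because C11 becomes CH2 in the next step.

Step 12
Reactants: 20 O-{(2,3,5,6-tetramethoxyphenyl)[(1R,2S,4aS,8aS)-1,2,4a,5-tetramethyl-1,2,3,4,4a,7,8,8a-octahydronaphthalen-2-yl]methyl} S-methyl carbonodithioate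
Product: 21 3-{[(1R,2R,4aS,8aS)-1,2,4a,5-tetramethyl-1,2,3,4,4a,7,8,8a-octahydronaphthalen-2-yl]methyl}-1,2,4,5-tetramethoxybenzene
Conditions: Bu3SnH, AIBN, toluene, 110 °C
Reagents that add atoms: none
Why: Barton–McCombie deoxygenation through a benzylic radical. The neutral radical conditions avoid a C11 cation next to quaternary C8 (1,2-shifts, attack by the alkene), and the xanthate has no β-hydrogen for thermal elimination.

Step 13
Reactants: 21 3-{[(1R,2R,4aS,8aS)-1,2,4a,5-tetramethyl-1,2,3,4,4a,7,8,8a-octahydronaphthalen-2-yl]methyl}-1,2,4,5-tetramethoxybenzene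
Product: 22 2,5-dimethoxy-3-{[(1R,2R,4aS,8aS)-1,2,4a,5-tetramethyl-1,2,3,4,4a,7,8,8a-octahydronaphthalen-2-yl]methyl}cyclohexa-2,5-diene-1,4-dione
Conditions: (NH4)2Ce(NO3)6, MeCN/H2O, 0 °C
Reagents that add atoms: water, O
Why: Oxidative demethylation of a para-dimethoxy pair by tetravalent cerium gives the p-quinone. The two possible para pairs are equivalent by the symmetry of the arene, so one quinone should form, and the isolated trisubstituted alkene is not expected to react at 0 °C.

Step 14
Reactants: 22 2,5-dimethoxy-3-{[(1R,2R,4aS,8aS)-1,2,4a,5-tetramethyl-1,2,3,4,4a,7,8,8a-octahydronaphthalen-2-yl]methyl}cyclohexa-2,5-diene-1,4-dione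
Product: 23 2-hydroxy-5-methoxy-3-{[(1R,2R,4aS,8aS)-1,2,4a,5-tetramethyl-1,2,3,4,4a,7,8,8a-octahydronaphthalen-2-yl]methyl}cyclohexa-2,5-diene-1,4-dione
Conditions: KOH, MeOH/H2O, rt; then HCl (aq)
Reagents that add atoms: potassium hydroxide, [K+].[OH-]
Why: Addition–elimination of hydroxide at a vinylogous ester carbon. The methoxy group next to the bulky alkyl chain is twisted out of conjugation and should be the one replaced, as in related 3-alkyl-2,5-dimethoxybenzoquinones; the resulting hydroxyquinone anion resists further attack at room temperature.

Step 15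
Reactants: 23 2-hydroxy-5-methoxy-3-{[(1R,2R,4aS,8aS)-1,2,4a,5-tetramethyl-1,2,3,4,4a,7,8,8a-octahydronaphthalen-2-yl]methyl}cyclohexa-2,5-diene-1,4-dione
Product: 24 methyl (1R,5S)-1-hydroxy-3-methoxy-4-oxo-5-{[(1R,2R,4aS,8aS)-1,2,4a,5-tetramethyl-1,2,3,4,4a,7,8,8a-octahydronaphthalen-2-yl]methyl}cyclopent-2-ene-1-carboxylate (dysidenone B)
Conditions: NaOMe, MeOH, rt → 50 °C; then AcOH; separation of diastereomers by HPLC
Reagents that add atoms: sodium methoxide, C[O-].[Na+]
Why: Benzilic ester rearrangement with ring contraction: methoxide adds to the carbonyl carbon of the 1,2-dicarbonyl tautomer that carried the hydroxyl, the ring bond to the alkyl-bearing carbon shifts to the neighbouring carbonyl, and protonation gives the CH next to the new tertiary alkoxide. The carbinol centre forms without control from the distant decalin and the adjacent CH is epimerisable, so 24 should form together with its ring-C diastereomers; it is separated, and isomers differing only at the CH can be re-equilibrated with base.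

## Compound list

1 | 3-methylcyclopent-2-en-1-one | CC1=CC(=O)CC1 | starting material
2 | prop-1-en-2-ylmagnesium bromide | CC(=C)[Mg]Br | starting material
3 | bromomagnesium (3S)-3-methyl-3-(prop-1-en-2-yl)cyclopent-1-en-1-olate | Br[Mg]OC1=C[C@@](C)(C(C)=C)CC1 | intermediate (not isolated)
4 | trimethyl{[(3S)-3-methyl-3-(prop-1-en-2-yl)cyclopent-1-en-1-yl]oxy}silane | C[Si](C)(C)OC1=C[C@@](C)(C(C)=C)CC1 | intermediate
5 | 4-iodobut-1-ene | C=CCCI | starting material
6 | lithium (3S)-3-methyl-3-(prop-1-en-2-yl)cyclopent-1-en-1-olate | [Li+].[O-]C1=C[C@@](C)(C(C)=C)CC1 | intermediate (not isolated)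
7 | (3S)-2-(but-3-en-1-yl)-3-methyl-3-(prop-1-en-2-yl)cyclopentan-1-one (C2 epimers) | O=C1CC[C@](C)(C(C)=C)C1CCC=C | intermediate
8 | (3aS,7aS)-3a,4-dimethyl-2,3,3a,6,7,7a-hexahydro-1H-inden-1-one | O=C1CC[C@]2(C)C(C)=CCC[C@H]12 | intermediate
9 | methyl 2-methyl-3-oxobutanoate | CC(=O)C(C)C(=O)OC | starting material
10 | methyl 2-diazopropanoate | CC(=[N+]=[N-])C(=O)OC | intermediate
11 | methyl (2S,4aS,8aS)-2,4a,5-trimethyl-1-oxo-1,2,3,4,4a,7,8,8a-octahydronaphthalene-2-carboxylate | COC(=O)[C@@]1(C)CC[C@]2(C)C(C)=CCC[C@@H]2C1=O | intermediate
12 | methyl (2S,4aS,8aR)-2,4a,5-trimethyl-1-oxo-1,2,3,4,4a,7,8,8a-octahydronaphthalene-2-carboxylate | COC(=O)[C@@]1(C)CC[C@]2(C)C(C)=CCC[C@H]2C1=O | intermediate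
13 | methyl (2S,4aS,8aS)-2,4a,5-trimethyl-1-methylidene-1,2,3,4,4a,7,8,8a-octahydronaphthalene-2-carboxylate | COC(=O)[C@@]1(C)CC[C@]2(C)C(C)=CCC[C@H]2C1=C | intermediate
14 | methyl (1R,2S,4aS,8aS)-1,2,4a,5-tetramethyl-1,2,3,4,4a,7,8,8a-octahydronaphthalene-2-carboxylate | COC(=O)[C@@]1(C)CC[C@]2(C)C(C)=CCC[C@H]2[C@H]1C | intermediate
15 | [(1R,2S,4aS,8aS)-1,2,4a,5-tetramethyl-1,2,3,4,4a,7,8,8a-octahydronaphthalen-2-yl]methanol | OC[C@@]1(C)CC[C@]2(C)C(C)=CCC[C@H]2[C@H]1C | intermediate
16 | (1R,2S,4aS,8aS)-1,2,4a,5-tetramethyl-1,2,3,4,4a,7,8,8a-octahydronaphthalene-2-carbaldehyde | O=C[C@@]1(C)CC[C@]2(C)C(C)=CCC[C@H]2[C@H]1C | intermediate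
17 | 1,2,4,5-tetramethoxybenzene | COc1cc(OC)c(OC)cc1OC | starting material
18 | (2,3,5,6-tetramethoxyphenyl)lithium | COc1cc(OC)c(OC)c([Li])c1OC | intermediate (not isolated)
19 | lithium (2,3,5,6-tetramethoxyphenyl)[(1R,2S,4aS,8aS)-1,2,4a,5-tetramethyl-1,2,3,4,4a,7,8,8a-octahydronaphthalen-2-yl]methanolate (both C11 epimers) | [Li+].[O-]C(c1c(OC)c(OC)cc(OC)c1OC)[C@@]1(C)CC[C@]2(C)C(C)=CCC[C@H]2[C@H]1C | intermediate (not isolated)
20 | O-{(2,3,5,6-tetramethoxyphenyl)[(1R,2S,4aS,8aS)-1,2,4a,5-tetramethyl-1,2,3,4,4a,7,8,8a-octahydronaphthalen-2-yl]methyl} S-methyl carbonodithioate (both C11 epimers) | CSC(=S)OC(c1c(OC)c(OC)cc(OC)c1OC)[C@@]1(C)CC[C@]2(C)C(C)=CCC[C@H]2[C@H]1C | intermediate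
21 | 3-{[(1R,2R,4aS,8aS)-1,2,4a,5-tetramethyl-1,2,3,4,4a,7,8,8a-octahydronaphthalen-2-yl]methyl}-1,2,4,5-tetramethoxybenzene | COc1cc(OC)c(OC)c(C[C@@]2(C)CC[C@]3(C)C(C)=CCC[C@H]3[C@H]2C)c1OC | intermediate
22 | 2,5-dimethoxy-3-{[(1R,2R,4aS,8aS)-1,2,4a,5-tetramethyl-1,2,3,4,4a,7,8,8a-octahydronaphthalen-2-yl]methyl}cyclohexa-2,5-diene-1,4-dione | COC1=CC(=O)C(OC)=C(C[C@@]2(C)CC[C@]3(C)C(C)=CCC[C@H]3[C@H]2C)C1=O | intermediate
23 | 2-hydroxy-5-methoxy-3-{[(1R,2R,4aS,8aS)-1,2,4a,5-tetramethyl-1,2,3,4,4a,7,8,8a-octahydronaphthalen-2-yl]methyl}cyclohexa-2,5-diene-1,4-dione | COC1=CC(=O)C(O)=C(C[C@@]2(C)CC[C@]3(C)C(C)=CCC[C@H]3[C@H]2C)C1=O | intermediate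
24 | methyl (1R,5S)-1-hydroxy-3-methoxy-4-oxo-5-{[(1R,2R,4aS,8aS)-1,2,4a,5-tetramethyl-1,2,3,4,4a,7,8,8a-octahydronaphthalen-2-yl]methyl}cyclopent-2-ene-1-carboxylate (dysidenone B) | COC(=O)[C@@]1(O)C=C(OC)C(=O)[C@H]1C[C@@]1(C)CC[C@]2(C)C(C)=CCC[C@H]2[C@H]1C | target

## Step count and least certain steps

Total step count: 15. Longest linear sequence: 14 steps (steps 1–3 and 5–15); step 4 is a one-step side branch.

Step 5 (key step). What may go wrong:
- slow addition of the fully substituted diazo carbon to a cyclopentanone carbonyl that has a tertiary neighbour;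
- loss of the diazo ester by 1,2-hydride shift to an acrylate;
- migration of C10 in place of C7;
- a mismatched pairing of catalyst and substrate, giving poor face selectivity at C8.

Fallback, from 8 back to 11: homologation of 8 with the unhindered methyl diazoacetate and BF3·OEt2 (ring expansion with migration of C7) would give methyl (4aS,8aS)-4a,5-dimethyl-1-oxo-1,2,3,4,4a,7,8,8a-octahydronaphthalene-2-carboxylate F1. Its stabilised enolate would then be C-methylated with MeI under a chiral quaternary ammonium phase-transfer catalyst to give 11. Reagent control is wanted because axial attack on the cis-fused enolate is expected to favour the β-face, which would give the wrong C8 epimer.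

Step 8. What may go wrong:
- poor facial selectivity, because the α-face carries the axial C8 methyl on the neighbouring carbon while the β-face carries the syn-axial C5 methyl;
- attraction of the catalyst surface to the ester on the β-side;
- competing reduction or migration of the C3=C4 alkene.

Fallback, from 13 back to 15: the hydrogenation is moved to a substrate whose β-face is shielded by a large, non-coordinating group. Reduction of 13 with LiAlH4 would give [(2S,4aS,8aS)-2,4a,5-trimethyl-1-methylidene-1,2,3,4,4a,7,8,8a-octahydronaphthalen-2-yl]methanol F2. Silylation (i-Pr3SiCl, imidazole) would give triisopropyl{[(2S,4aS,8aS)-2,4a,5-trimethyl-1-methylidene-1,2,3,4,4a,7,8,8a-octahydronaphthalen-2-yl]methoxy}silane F3. Hydrogenation (H2, PtO2) would give triisopropyl{[(1R,2S,4aS,8aS)-1,2,4a,5-tetramethyl-1,2,3,4,4a,7,8,8a-octahydronaphthalen-2-yl]methoxy}silane F4, and Bu4NF would release 15.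

Step 6. What may go wrong: incomplete enolisation of the hindered tertiary C10–H, or an equilibrium that does not lie far enough on the trans side; without chelation the two ring fusions are estimated to be close in energy.

Fallback, from 11 back to 12: kinetic instead of thermodynamic control. Irreversible deprotonation with KN(SiMe3)2 in THF at −78 °C would give potassium (2S,4aR)-2-(methoxycarbonyl)-2,4a,5-trimethyl-2,3,4,4a,7,8-hexahydronaphthalen-1-olate F5. A quench with acetic acid at −78 °C follows; axial protonation anti to the neighbouring C5 methyl should give 12.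

Step 15. What may go wrong:
- lack of facial control in the 1,2-shift, which gives both configurations at the carbinol carbon;
- epimerisation at the adjacent CH;
- exchange or loss of the enol ether under prolonged base.

Fallback, from 23 back to 24: benzilic acid rearrangement with aqueous KOH would give (1R,5S)-1-hydroxy-3-methoxy-4-oxo-5-{[(1R,2R,4aS,8aS)-1,2,4a,5-tetramethyl-1,2,3,4,4a,7,8,8a-octahydronaphthalen-2-yl]methyl}cyclopent-2-ene-1-carboxylic acid F6 together with its diastereomers. These would be separated by fractional crystallisation of their salts with an enantiopure amine such as (R)-1-phenylethanamine. Esterification with (trimethylsilyl)diazomethane in MeOH/toluene would then give 24.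

Step 7. What may go wrong: failure of the methylene reagent to reach a carbonyl flanked by a quaternary and a tertiary carbon and covered on both faces by axial methyls, or Lewis-acid-induced epimerisation at C10.

Fallback, from 12 back to 13: Peterson olefination. Addition of Me3SiCH2Li/CeCl3 (the organocerium reagent adds to hindered, enolisable ketones and spares the hindered ester) would give methyl (2S,4aS,8aR)-1-hydroxy-2,4a,5-trimethyl-1-[(trimethylsilyl)methyl]-1,2,3,4,4a,7,8,8a-octahydronaphthalene-2-carboxylate F7. Acid-induced anti elimination (aqueous HF, MeCN) would give 13; KH is avoided because the β-alkoxy ester could cleave by retro-aldol.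

Step 1. What may go wrong: erosion of enantioselectivity in forming a quaternary centre on a five-membered enone, and competing 1,2-addition of the Grignard reagent.

Fallback, from 1 back to 7:
- Conjugate addition of the α-silylvinyl alane diisobutyl[1-(trimethylsilyl)ethenyl]aluminium F8 (from ethynyltrimethylsilane and i-Bu2AlH) with Cu(OTf)2 and a chiral imidazolinium salt as NHC precursor, a variant with good support for β-substituted cyclopentenones. O-Silylation (Me3SiOTf) would give trimethyl{[(3S)-3-methyl-3-[1-(trimethylsilyl)ethenyl]cyclopent-1-en-1-yl]oxy}silane F9.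
- MeLi, then 5, would give (3S)-2-(but-3-en-1-yl)-3-methyl-3-[1-(trimethylsilyl)ethenyl]cyclopentan-1-one F10.
- Ipso-iododesilylation with N-iodosuccinimide would give (3S)-2-(but-3-en-1-yl)-3-(1-iodoethenyl)-3-methylcyclopentan-1-one F11.
- Negishi methylation (MeZnCl, Pd(PPh3)4, THF) would give 7.

## Further compounds

F1 | step 5 | methyl (4aS,8aS)-4a,5-dimethyl-1-oxo-1,2,3,4,4a,7,8,8a-octahydronaphthalene-2-carboxylate (C2 epimers and enol) | COC(=O)C1CC[C@]2(C)C(C)=CCC[C@@H]2C1=O
F2 | step 8 | [(2S,4aS,8aS)-2,4a,5-trimethyl-1-methylidene-1,2,3,4,4a,7,8,8a-octahydronaphthalen-2-yl]methanol | OC[C@@]1(C)CC[C@]2(C)C(C)=CCC[C@H]2C1=C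
F3 | step 8 | triisopropyl{[(2S,4aS,8aS)-2,4a,5-trimethyl-1-methylidene-1,2,3,4,4a,7,8,8a-octahydronaphthalen-2-yl]methoxy}silane | CC(C)[Si](OC[C@@]1(C)CC[C@]2(C)C(C)=CCC[C@H]2C1=C)(C(C)C)C(C)C
F4 | step 8 | triisopropyl{[(1R,2S,4aS,8aS)-1,2,4a,5-tetramethyl-1,2,3,4,4a,7,8,8a-octahydronaphthalen-2-yl]methoxy}silane | CC(C)[Si](OC[C@@]1(C)CC[C@]2(C)C(C)=CCC[C@H]2[C@H]1C)(C(C)C)C(C)C
F5 | step 6 | potassium (2S,4aR)-2-(methoxycarbonyl)-2,4a,5-trimethyl-2,3,4,4a,7,8-hexahydronaphthalen-1-olate | COC(=O)[C@@]1(C)CC[C@]2(C)C(C)=CCCC2=C1[O-].[K+]
F6 | step 15 | (1R,5S)-1-hydroxy-3-methoxy-4-oxo-5-{[(1R,2R,4aS,8aS)-1,2,4a,5-tetramethyl-1,2,3,4,4a,7,8,8a-octahydronaphthalen-2-yl]methyl}cyclopent-2-ene-1-carboxylic acid | OC(=O)[C@@]1(O)C=C(OC)C(=O)[C@H]1C[C@@]1(C)CC[C@]2(C)C(C)=CCC[C@H]2[C@H]1C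
F7 | step 7 | methyl (2S,4aS,8aR)-1-hydroxy-2,4a,5-trimethyl-1-[(trimethylsilyl)methyl]-1,2,3,4,4a,7,8,8a-octahydronaphthalene-2-carboxylate (C1 epimers) | COC(=O)[C@@]1(C)CC[C@]2(C)C(C)=CCC[C@H]2C1(O)C[Si](C)(C)C
F8 | step 1 | diisobutyl[1-(trimethylsilyl)ethenyl]aluminium | CC(C)C[Al](CC(C)C)C(=C)[Si](C)(C)C
F9 | step 1 | trimethyl{[(3S)-3-methyl-3-[1-(trimethylsilyl)ethenyl]cyclopent-1-en-1-yl]oxy}silane | C[Si](C)(C)OC1=C[C@@](C)(C(=C)[Si](C)(C)C)CC1
F10 | step 1 | (3S)-2-(but-3-en-1-yl)-3-methyl-3-[1-(trimethylsilyl)ethenyl]cyclopentan-1-one (C2 epimers) | O=C1CC[C@](C)(C(=C)[Si](C)(C)C)C1CCC=C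
F11 | step 1 | (3S)-2-(but-3-en-1-yl)-3-(1-iodoethenyl)-3-methylcyclopentan-1-one (C2 epimers) | O=C1CC[C@](C)(C(I)=C)C1CCC=C
A1 | alternative 1 | dimethyl 2-ethynyl-2-[(3E,7Z)-3-methyl-7-(triisopropylsilyloxy)nona-3,7-dien-1-yl]propanedioate | C#CC(C(=O)OC)(C(=O)OC)CC/C(C)=C/CC/C(O[Si](C(C)C)(C(C)C)C(C)C)=C/C
A2 | alternative 1 | dimethyl (4aS,5R,8aR)-4a,5-dimethyl-1-methylidene-6-oxooctahydronaphthalene-2,2(1H)-dicarboxylate | C=C1C(C(=O)OC)(C(=O)OC)CC[C@]2(C)[C@@H](C)C(=O)CC[C@H]21
A3 | alternative 2 | 3-{[(1S,4aS,8aS)-2,5,5,8a-tetramethyl-1,4,4a,5,6,7,8,8a-octahydronaphthalen-1-yl]methyl}-1,2,4,5-tetramethoxybenzene | COc1cc(OC)c(OC)c(C[C@H]2C(C)=CC[C@H]3C(C)(C)CCC[C@]23C)c1OC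
A4 | alternative 2 | 3-{[(1R,2R,4aS,8aS)-1,2,4a,5-tetramethyl-1,2,3,4,4a,7,8,8a-octahydronaphthalen-2-yl]methyl}-1,2,4,5-tetramethoxybenzene | COc1cc(OC)c(OC)c(C[C@@]2(C)CC[C@]3(C)C(C)=CCC[C@H]3[C@H]2C)c1OC
A5 | alternative 3 | tert-butyldimethyl{[(3Z)-penta-1,3-dien-3-yl]oxy}silane | C=C/C(O[Si](C)(C)C(C)(C)C)=C/C
A6 | alternative 3 | 3-methylcyclohex-2-en-1-one | CC1=CC(=O)CCC1
A7 | alternative 3 | (4aR,5S,8aS)-6-[(tert-butyldimethylsilyl)oxy]-4a,5-dimethyl-3,4,4a,5,8,8a-hexahydronaphthalen-1(2H)-one | O=C1CCC[C@]2(C)[C@H](C)C(O[Si](C)(C)C(C)(C)C)=CC[C@H]12
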